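The earlier runs and the new flask stem from a simulated flask for an exercise, noise included.

The ratio of Z near its early top to Z at the end of a run says whether waiting pays when G goes into this closed flask.

| flask | G | remark | time |
|---|---|---|---|
| west | 0.65 M | run made earlier |  |
| north | 0.98 M | run made earlier |  |
| flask | 1.3 M |  | 10 h |

- west (time / h: Z / %, D / %): 0.100: 73.4, 15.1; 0.200: 74.4, 14.9; 0.500: 67.9, 13.5; 1.00: 65.1, 10.0; 2.00: 68.2, 4.0; 5.00: 69.5, 0.7; 10.0: 69.0, 0.6
- north (time / h: Z / %, D / %): 0.100: 73.7, 15.1; 0.200: 74.0, 15.1; 0.500: 66.7, 14.3; 1.00: 63.8, 12.3; 2.00: 64.5, 8.9; 5.00: 69.6, 1.5; 10.0: 69.1, 1.3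

(scatter of a reading: 0.3 percentage points)

- a reading or a percentage of D counts all its forms, free or not

- time up to 10 h at which Z stands highest
- the amount of Z, in percent of the G charged, at that time

Does the charge move the early curve? From west to north the charge grows 1.51-fold, yet north over west for Z at 0.100 h reads 1.00, so the early percentages of the new flask are taken from these runs.

Can late Z overtake them? Both runs pooled, the readings of Z at 0.200 h over those at 10.0 h give 1.07, the peak-to-plateau ratio. It stands above one, so the top is sought early.

Where, then? Pooled Z rises just 0.65 percentage points from 0.100 h to 0.200 h, then drops by 0.500 h. The reckoning here therefore takes the geometric mean of those two times, 0.141 h, at about 74.2%.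

The forecast says 0.2 h and 74.2%: “The maximum should therefore remain early”. Its time is later than the reckoned one.

The flask gives 0.141 h and 75.3%.

    D → E (k = 0.00189 min⁻¹)
    G ⇌ D (K = 2.78, k = 0.0795 min⁻¹)
    L ⇌ Z (K = 2.50, k = 0.0368 min⁻¹)
    D ⇌ L (K = 30.0, k = 5.47 × 10⁻⁴ min⁻¹)
    X ⇌ D, rate k5*(cs5 - [D]) while solid is left; crystals form when [D] > cs5 (solubility = 33.0 mM, k = 0.349 min⁻¹)
    Z ⇌ G (k = 0.00184 min⁻¹)

The flask's top comes before the forward half-life of L to Z, which is 0.31 h, about twice as long. In the flask, Z over L stands at 11.5 at the top and at 2.50 after 10.0 h, close to the 2.50 of the L–Z equilibrium: kinetic against thermodynamic control. Top over end in this flask is 1.09, against the 1.07 from the runs.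

For the neighbour flask with 2.2 M of G, 1.07 on its top of 75.2% gives an end level of 70.3%. The computed Z there is 66.0% after 10.0 h, with X still at 4.13%.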